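**Plan**

- Cuts: the styryl CH–aryl bond (late intermolecular Heck), the pyranone of the ring-bound coumarin (phenol ortho-formylation and Wittig lactonisation), the vinyl C=C (methylenation of a lactol), and the ring C6–aryl bond together with an aryl ester C–O bond.
- Enabling feature: number the cyclohexene C1 (quaternary; CH3 and styryl carbon Cβ), C2/C3 (CH2), C4 (=C–CH3), C5 (=CH), C6 (CH–aryl). The methyl-bearing carbons C1 and C4 are para, as in p-toluic acid, and the C6 aryl is cis to Cβ. A 2-iodoaryl ester placed at Cβ of a Birch-derived 1,4-dimethylcyclohexa-2,5-diene can therefore pass its arene to C6.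
- Ring order: Birch reductive methylation gives the carbocycle; the tethered Heck closes a δ-lactone on it; C2=C3 is saturated; the lactone is opened to phenol plus vinyl; the phenol is annulated to the first coumarin; the second coumarin is attached last.
- Stereochemistry: both stereocentres arise in the Heck step. The ester tether fixes the cis relation, and a chiral bisphosphine on cationic palladium picks one enantiotopic alkene. The E-alkene comes from the final Heck coupling.

Key step: step 6

Remark: the Birch dianion is flat at C1, so its methylation is assumed to give both C4 epimers of the acid; the pair is carried into step 5 and the cis-dimethyl ester is isolated there.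

**Step 1**
Reactants: 1 p-toluic acid
Product: 3 cis-1,4-dimethylcyclohexa-2,5-diene-1-carboxylic acid, via dilithium dienediolate 2 (not isolated)
Conditions: Li, NH3(l)/THF, −78 °C; then MeI, −78 °C to rt; aq. HCl work-up
Reagents that add atoms: iodomethane, CI
Why: Birch reduction of the benzoic acid stops at the carboxylate-stabilised dienediolate (C4 already protonated by ammonia), which is C-methylated at C1 (Birch reductive alkylation); attack on both faces is expected, so 3 should form alongside its trans-dimethyl epimer.

**Step 2**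
Reactants: 4 3-methoxyphenol
Product: 5 1-methoxy-3-(methoxymethoxy)benzene
Conditions: MOMCl, i-Pr2NEt, CH2Cl2, 0 °C to rt
Reagents that add atoms: chloromethyl methyl ether, COCCl
Why: O-alkylation of the phenol (Williamson-type) installs a MOM ether that later directs the metalation.

**Step 3**
Reactants: 5 1-methoxy-3-(methoxymethoxy)benzene
Product: 7 2-iodo-1-methoxy-3-(methoxymethoxy)benzene, via 2-lithio aryl ether 6 (not isolated)
Conditions: n-BuLi, THF, 0 °C; then I2, −78 °C to rt
Reagents that add atoms: iodine, II
Why: Directed ortho-metalation removes the proton flanked by the OMe and OMOM groups, and the aryllithium is trapped by iodine.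

**Step 4**
Reactants: 7 2-iodo-1-methoxy-3-(methoxymethoxy)benzene
Product: 8 2-iodo-3-methoxyphenol
Conditions: HCl, MeOH, 50 °C
Reagents that add atoms: none
Why: Acid-catalysed acetal methanolysis removes the MOM group and leaves the aryl iodide and the methyl ether untouched.

**Step 5**
Reactants: 3 cis-1,4-dimethylcyclohexa-2,5-diene-1-carboxylic acid (charged as the epimer pair from step 1); 8 2-iodo-3-methoxyphenol
Product: 9 2-iodo-3-methoxyphenyl cis-1,4-dimethylcyclohexa-2,5-diene-1-carboxylate
Conditions: DCC, DMAP (cat.), CH2Cl2, 0 °C to rt; cis ester freed from its C4 epimer by chromatography on AgNO3-impregnated silica gel and recrystallisation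
Reagents that add atoms: none
Why: Steglich esterification joins the hindered dienoic acid to the phenol without an acyl chloride that could aromatise by decarbonylation, and the heavy-atom esters should be crystalline enough to separate and to assign by X-ray diffraction, which matters because only the cis-dimethyl ester can complete the following Heck cycle.

**Step 6**
Reactants: 9 2-iodo-3-methoxyphenyl cis-1,4-dimethylcyclohexa-2,5-diene-1-carboxylate
Product: 10 (6aS,10aS)-1-methoxy-6a,9-dimethyl-6a,10a-dihydro-6H-benzo[c]chromen-6-one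
Conditions: Pd2(dba)3·CHCl3 (5 mol %), BINAP (12 mol %, whichever enantiomer delivers 6aS,10aS), Ag3PO4 (2 equiv), NMP, 80 °C
Reagents that add atoms: none
Why: Oxidative addition of the C–I bond to zerovalent palladium and iodide abstraction by silver give a cationic aryl–palladium–BINAP complex, which adds syn across one of the two enantiotopic ring alkenes and then loses the syn hydrogen H-4 by β-hydride elimination to leave the C9=C10 bond (ring C4=C5); the closest known reaction type is the asymmetric intramolecular Heck desymmetrisation of 1,1-disubstituted cyclohexa-2,5-dienes. The δ-lactone closes in the 6-exo-trig mode, the 7-endo alternative being disfavoured by the three-atom tether. The aryl-bearing centre C10a is controlled by the tether, which can deliver the arene only to the ring face that carries the ester, so the ring fusion is cis. The quaternary centre C6a becomes stereogenic through the choice between the two alkenes and is controlled by the chiral bisphosphine; the BINAP antipode that leads to (6aS,10aS) is to be fixed in a pilot run. The step needs enantiotopic-group selectivity and regioselective β-hydride loss: the cis-dimethyl arrangement puts H-4 on the palladium face, whereas H-10a is anti and the quaternary carbon has no hydrogen, so the diene can form only towards C4. Geminal substitution at the ester α-carbon helps to populate the reactive s-cis ester rotamer, and silver-promoted halide removal should keep palladium hydride re-addition and alkene migration low.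

**Step 7**
Reactants: 10 (6aS,10aS)-1-methoxy-6a,9-dimethyl-6a,10a-dihydro-6H-benzo[c]chromen-6-one
Product: 11 (6aS,10aS)-1-methoxy-6a,9-dimethyl-6a,7,8,10a-tetrahydro-6H-benzo[c]chromen-6-one
Conditions: 2-nitrobenzenesulfonyl hydrazide, Et3N, CH2Cl2, rt
Reagents that add atoms: none
Why: Diimide reduction transfers H2 in a concerted syn fashion and is slowed strongly by alkene substitution, so the cis-disubstituted C7=C8 bond of the diene should be saturated while the trisubstituted C9=C10 bond, the lactone and both stereocentres stay untouched.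

**Step 8**
Reactants: 11 (6aS,10aS)-1-methoxy-6a,9-dimethyl-6a,7,8,10a-tetrahydro-6H-benzo[c]chromen-6-one
Product: 12 (6aS,10aS)-1-methoxy-6a,9-dimethyl-6a,7,8,10a-tetrahydro-6H-benzo[c]chromen-6-ol
Conditions: i-Bu2AlH (1.2 equiv), CH2Cl2, −78 °C; aq. potassium sodium tartrate
Reagents that add atoms: none
Why: Partial hydride reduction of the lactone stops at the tetrahedral aluminate of the hindered neopentylic carbonyl at low temperature and should give the lactol (both C6 epimers) on work-up.

**Step 9**
Reactants: 12 (6aS,10aS)-1-methoxy-6a,9-dimethyl-6a,7,8,10a-tetrahydro-6H-benzo[c]chromen-6-ol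
Product: 14 2-[(1R,6R)-6-ethenyl-3,6-dimethylcyclohex-2-en-1-yl]-3-methoxyphenol, via ring-opened hydroxy aldehyde 13 (not isolated)
Conditions: Ph3PCH3Br, KOt-Bu (excess), THF, 0 °C to 50 °C; aq. NH4Cl
Reagents that add atoms: methyltriphenylphosphonium bromide, C[P+](c1ccccc1)(c1ccccc1)c1ccccc1.[Br-]
Why: Base opens the lactol to the phenoxide aldehyde, whose non-enolisable formyl group undergoes Wittig methylenation, and the quaternary α-carbon cannot epimerise.

**Step 10**
Reactants: 14 2-[(1R,6R)-6-ethenyl-3,6-dimethylcyclohex-2-en-1-yl]-3-methoxyphenol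
Product: 15 3-[(1R,6R)-6-ethenyl-3,6-dimethylcyclohex-2-en-1-yl]-2-hydroxy-4-methoxybenzaldehyde
Conditions: MgCl2, Et3N, (CH2O)n, MeCN, reflux; aq. HCl
Reagents that add atoms: paraformaldehyde (as formaldehyde), C=O
Why: Magnesium-mediated ortho-formylation (Casnati–Skattebøl) delivers formaldehyde from the magnesium phenoxide only to the single free ortho position, and a second formaldehyde oxidises the benzylic alkoxide to the aldehyde.

**Step 11**
Reactants: 15 3-[(1R,6R)-6-ethenyl-3,6-dimethylcyclohex-2-en-1-yl]-2-hydroxy-4-methoxybenzaldehyde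
Product: 17 8-[(1R,6R)-6-ethenyl-3,6-dimethylcyclohex-2-en-1-yl]-7-methoxy-2H-chromen-2-one, via ethyl 2-hydroxycinnamate 16 (not isolated)
Conditions: Ph3P=CHCO2Et, PhNEt2, 210 °C
Reagents that add atoms: ethyl (triphenylphosphoranylidene)acetate, CCOC(=O)C=P(c1ccccc1)(c1ccccc1)c1ccccc1
Why: Wittig olefination of the salicylaldehyde, thermal E/Z equilibration of the cinnamate and intramolecular transesterification should close the 2-pyranone (Wittig lactonisation).

**Step 12**
Reactants: 18 umbelliferone
Product: 19 7-hydroxy-8-iodo-2H-chromen-2-one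
Conditions: I2, KI, aq. NH3, rt; then acidification
Reagents that add atoms: iodine, II
Why: Electrophilic aromatic iodination of the phenoxide should take place at C8, the ortho position activated by both the 7-oxygen and the ring oxygen.

**Step 13**
Reactants: 19 7-hydroxy-8-iodo-2H-chromen-2-one
Product: 20 8-iodo-7-methoxy-2H-chromen-2-one
Conditions: MeI, K2CO3, acetone, reflux
Reagents that add atoms: iodomethane, CI
Why: Williamson O-methylation of the phenol.

**Step 14**
Reactants: 17 8-[(1R,6R)-6-ethenyl-3,6-dimethylcyclohex-2-en-1-yl]-7-methoxy-2H-chromen-2-one; 20 8-iodo-7-methoxy-2H-chromen-2-one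
Product: 21 7-methoxy-8-[(E)-2-[(1R,2R)-2-(7-methoxy-2-oxo-2H-chromen-8-yl)-1,4-dimethylcyclohex-3-en-1-yl]ethenyl]-2H-chromen-2-one
Conditions: Pd(OAc)2 (10 mol %), n-Bu4NCl, NaHCO3, DMF, 90 °C
Reagents that add atoms: none
Why: Intermolecular Heck reaction in which the arylpalladium adds to the unsubstituted vinyl terminus (the internal carbon sits on a quaternary centre) and syn β-hydride elimination, possible only from the new benzylic carbon, should give the E-styrene without touching the stereocentres.

**Compound list**

1 | p-toluic acid (4-methylbenzoic acid) | Cc1ccc(C(=O)O)cc1 | starting material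
2 | dilithium (4-methylcyclohexa-2,5-dien-1-ylidene)methanediolate | CC1C=CC(=C([O-])[O-])C=C1.[Li+].[Li+] | intermediate
3 | cis-1,4-dimethylcyclohexa-2,5-diene-1-carboxylic acid (both methyls on one ring face; achiral) | C[C@@H]1C=C[C@@](C)(C(=O)O)C=C1 | intermediate
4 | 3-methoxyphenol | COc1cccc(O)c1 | starting material
5 | 1-methoxy-3-(methoxymethoxy)benzene | COCOc1cccc(OC)c1 | intermediate
6 | 2-lithio-1-methoxy-3-(methoxymethoxy)benzene | COCOc1cccc(OC)c1[Li] | intermediate
7 | 2-iodo-1-methoxy-3-(methoxymethoxy)benzene | COCOc1cccc(OC)c1I | intermediate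
8 | 2-iodo-3-methoxyphenol | COc1cccc(O)c1I | intermediate
9 | 2-iodo-3-methoxyphenyl cis-1,4-dimethylcyclohexa-2,5-diene-1-carboxylate (achiral) | C[C@@H]1C=C[C@@](C)(C(=O)Oc2cccc(OC)c2I)C=C1 | intermediate
10 | (6aS,10aS)-1-methoxy-6a,9-dimethyl-6a,10a-dihydro-6H-benzo[c]chromen-6-one (cis-fused, 7,9-diene) | O=C2[C@@]1(C)C=CC(C)=C[C@H]1c1c(OC)cccc1O2 | intermediate
11 | (6aS,10aS)-1-methoxy-6a,9-dimethyl-6a,7,8,10a-tetrahydro-6H-benzo[c]chromen-6-one | O=C2[C@@]1(C)CCC(C)=C[C@H]1c1c(OC)cccc1O2 | intermediate
12 | (6aS,10aS)-1-methoxy-6a,9-dimethyl-6a,7,8,10a-tetrahydro-6H-benzo[c]chromen-6-ol (lactol, C6 epimers) | OC2[C@@]1(C)CCC(C)=C[C@H]1c1c(OC)cccc1O2 | intermediate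
13 | (1S,2S)-2-(2-hydroxy-6-methoxyphenyl)-1,4-dimethylcyclohex-3-ene-1-carbaldehyde | O=C[C@@]1(C)CCC(C)=C[C@H]1c1c(OC)cccc1O | intermediate
14 | 2-[(1R,6R)-6-ethenyl-3,6-dimethylcyclohex-2-en-1-yl]-3-methoxyphenol | C=C[C@@]1(C)CCC(C)=C[C@H]1c1c(OC)cccc1O | intermediate
15 | 3-[(1R,6R)-6-ethenyl-3,6-dimethylcyclohex-2-en-1-yl]-2-hydroxy-4-methoxybenzaldehyde | C=C[C@@]1(C)CCC(C)=C[C@H]1c1c(OC)ccc(C=O)c1O | intermediate
16 | ethyl 3-{3-[(1R,6R)-6-ethenyl-3,6-dimethylcyclohex-2-en-1-yl]-2-hydroxy-4-methoxyphenyl}prop-2-enoate (E/Z mixture) | C=C[C@@]1(C)CCC(C)=C[C@H]1c1c(OC)ccc(C=CC(=O)OCC)c1O | intermediate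
17 | 8-[(1R,6R)-6-ethenyl-3,6-dimethylcyclohex-2-en-1-yl]-7-methoxy-2H-chromen-2-one | C=C[C@@]1(C)CCC(C)=C[C@H]1c1c(OC)ccc2ccc(=O)oc12 | intermediate
18 | umbelliferone (7-hydroxy-2H-chromen-2-one) | O=c1ccc2ccc(O)cc2o1 | starting material
19 | 7-hydroxy-8-iodo-2H-chromen-2-one | O=c1ccc2ccc(O)c(I)c2o1 | intermediate
20 | 8-iodo-7-methoxy-2H-chromen-2-one | COc1ccc2ccc(=O)oc2c1I | intermediate
21 | 7-methoxy-8-[(E)-2-[(1R,2R)-2-(7-methoxy-2-oxo-2H-chromen-8-yl)-1,4-dimethylcyclohex-3-en-1-yl]ethenyl]-2H-chromen-2-one (CNP0156435.1) | COc1ccc2ccc(=O)oc2c1/C=C/[C@@]1(C)CCC(C)=C[C@H]1c1c(OC)ccc2ccc(=O)oc12 | target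

**Step count**

Total steps: 14. Longest linear sequence: 11 steps (steps 2 to 11 and 14, from 3-methoxyphenol).

**Steps most likely to fail**

1. Step 6. The ligand-bound cationic palladium may distinguish the two enantiotopic alkenes poorly at the temperature the ester tether demands, and hydrodeiodination may compete while the ester rests in its unreactive rotamer. Fallback (resolution in place of catalyst control), from 9 back to 10: the cyclisation is run with an achiral ligand set (Pd(OAc)2, PPh3, Ag2CO3, MeCN, 80 °C). The tether still enforces the cis fusion, so 10 should form as a racemate together with its mirror image (6aR,10aR)-1-methoxy-6a,9-dimethyl-6a,10a-dihydro-6H-benzo[c]chromen-6-one F1. Preparative chromatography on a chiral stationary phase separates the two, and the route continues from 10.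

2. Step 1. Iodomethane may attack both faces of the planar dienediolate at C1 with little preference, and the epimeric acids or their esters may then co-elute and co-crystallise in step 5. Fallback (no C4 stereocentre in the precursor), from 8 back to 10:
   - Benzoic acid is put through the same Birch reductive methylation to give 1-methylcyclohexa-2,5-diene-1-carboxylic acid F2, in which C4 is a CH2 group and no epimers exist.
   - Steglich esterification with 8 gives 2-iodo-3-methoxyphenyl 1-methylcyclohexa-2,5-diene-1-carboxylate F3.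
   - Bis-allylic oxidation ((C5H5NH)2Cr2O7, t-BuOOH, Celite, benzene) gives 2-iodo-3-methoxyphenyl 1-methyl-4-oxocyclohexa-2,5-diene-1-carboxylate F4.
   - An enantioselective reductive Heck cyclisation (Pd(OAc)2, BINAP of the appropriate hand, HCO2Na, DMF, 60 °C) desymmetrises the dienone by the same tethered arylpalladation and should give (6aS,10aS)-1-methoxy-6a-methyl-10,10a-dihydro-6H-benzo[c]chromene-6,9(6aH)-dione F5.
   - Kinetic enolisation towards C10 and O-triflation (LiN(SiMe3)2, PhNTf2, THF, −78 °C) give (6aS,10aS)-1-methoxy-6a-methyl-6-oxo-6a,10a-dihydro-6H-benzo[c]chromen-9-yl trifluoromethanesulfonate F6.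
   - Negishi methylation (MeZnCl, Pd(PPh3)4, THF) replaces the triflate by methyl and gives 10.

3. Step 14. Oxidative addition and alkene insertion may be slow with the di-ortho-substituted iodide and the neopentylic vinyl group, so that hydrodeiodination and palladium precipitation outrun the coupling. Fallback (boron in place of direct arylation), from 17 back to 21: cross-metathesis of 17 with vinylboronic acid pinacol ester (second-generation Grubbs catalyst, CH2Cl2, 40 °C) should give 7-methoxy-8-[(1R,6R)-3,6-dimethyl-6-[(E)-2-(4,4,5,5-tetramethyl-1,3,2-dioxaborolan-2-yl)ethenyl]cyclohex-2-en-1-yl]-2H-chromen-2-one F7. Suzuki–Miyaura coupling of this boronate with 20 (Pd(OAc)2, SPhos, K3PO4, toluene/H2O, 80 °C) then gives 21 with retention of the E geometry.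

**Further compounds**

F1 | step 6 | (6aR,10aR)-1-methoxy-6a,9-dimethyl-6a,10a-dihydro-6H-benzo[c]chromen-6-one | O=C2[C@]1(C)C=CC(C)=C[C@@H]1c1c(OC)cccc1O2
F2 | step 1 | 1-methylcyclohexa-2,5-diene-1-carboxylic acid | CC1(C(=O)O)C=CCC=C1
F3 | step 1 | 2-iodo-3-methoxyphenyl 1-methylcyclohexa-2,5-diene-1-carboxylate | CC1(C(=O)Oc2cccc(OC)c2I)C=CCC=C1
F4 | step 1 | 2-iodo-3-methoxyphenyl 1-methyl-4-oxocyclohexa-2,5-diene-1-carboxylate | CC1(C(=O)Oc2cccc(OC)c2I)C=CC(=O)C=C1
F5 | step 1 | (6aS,10aS)-1-methoxy-6a-methyl-10,10a-dihydro-6H-benzo[c]chromene-6,9(6aH)-dione | O=C2[C@@]1(C)C=CC(=O)C[C@H]1c1c(OC)cccc1O2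
F6 | step 1 | (6aS,10aS)-1-methoxy-6a-methyl-6-oxo-6a,10a-dihydro-6H-benzo[c]chromen-9-yl trifluoromethanesulfonate | O=C2[C@@]1(C)C=CC(OS(=O)(=O)C(F)(F)F)=C[C@H]1c1c(OC)cccc1O2
F7 | step 14 | 7-methoxy-8-[(1R,6R)-3,6-dimethyl-6-[(E)-2-(4,4,5,5-tetramethyl-1,3,2-dioxaborolan-2-yl)ethenyl]cyclohex-2-en-1-yl]-2H-chromen-2-one | CC1(C)OB(/C=C/[C@@]2(C)CCC(C)=C[C@H]2c2c(OC)ccc3ccc(=O)oc23)OC1(C)C
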